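The side chain is cut between C11 (the CH2 on C9 of ring B, labdane numbering) and the carbinol carbon C12. The key step exploits the fact that the C12 oxygen is γ to the imide carbonyl C15: C12–C13–C14–C15 is tied up as a γ-butyrolactone that carries the C16 ester on C13 and a carboxylic acid on C12 (an ent-isocitrate lactone from (S)-malate). A nickel/photoredox decarboxylative C(sp3)–C(sp3) coupling joins this acid to the C11 bromide of a 2α,3β-dichloro-8(17)-ene decalin, itself made by cationic bicyclization of an enantioenriched dichloride, and sets C12 trans to C13. Ammonolysis then turns lactone and ester into the hydroxy succinimide.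

Key step: step 19

Remark (numbering): decalins are described with labdane numbering (ring carbons C1–C10, C11 on C9, C17 = exocyclic CH2 on C8, gem-dimethyl on C4, CH3 on C10, side chain C12–C16); α is the face of H-5, β the face of the C10 methyl.
Remark (assumptions): compounds 1, 4, 12, 22 and 23 are taken as commercial; in step 5 the enantiomer of the chiral ligand that delivers the (5R,6R)-dichloride is assumed to be chosen.

**Decalin fragment (steps 1–15)**

Step 1
Reactants: 1 prenyl acetate
Product: 2 (2E)-4-hydroxy-3-methylbut-2-en-1-yl acetate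
Conditions: SeO2 (cat.), t-BuOOH, salicylic acid (cat.), CH2Cl2, rt
Reagents that add atoms: tert-butyl hydroperoxide, CC(C)(C)OO
Why: Selenium dioxide allylic oxidation (ene reaction, then [2,3]-shift) should hydroxylate the (E)-methyl group selectively, fixing the E-trisubstituted alkene that later becomes C5=C10.

Step 2
Reactants: 2 (2E)-4-hydroxy-3-methylbut-2-en-1-yl acetate
Product: 3 (2E)-4-bromo-3-methylbut-2-en-1-yl acetate
Conditions: CBr4, PPh3, CH2Cl2, 0 °C
Reagents that add atoms: carbon tetrabromide, BrC(Br)(Br)Br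
Why: The Appel reaction should convert the primary allylic alcohol into the bromide without allylic transposition.

Step 3
Reactants: 3 (2E)-4-bromo-3-methylbut-2-en-1-yl acetate; 4 prop-2-yn-1-ol
Product: 5 (2E)-7-hydroxy-3-methylhept-2-en-5-yn-1-yl acetate
Conditions: CuI, NaI, K2CO3, DMF, rt
Reagents that add atoms: none
Why: Copper-mediated coupling of a terminal alkyne with a primary allylic bromide should give the skipped enyne by direct (α) substitution.

Step 4
Reactants: 5 (2E)-7-hydroxy-3-methylhept-2-en-5-yn-1-yl acetate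
Product: 6 (2E,5Z)-7-hydroxy-3-methylhepta-2,5-dien-1-yl acetate
Conditions: H2 (1 atm), Pd/CaCO3 poisoned with Pb(OAc)2 (Lindlar catalyst), quinoline, EtOAc, rt
Reagents that add atoms: none
Why: Lindlar semi-hydrogenation should give the Z-allylic alcohol by syn addition and leave the trisubstituted alkene untouched.

Step 5
Reactants: 6 (2E,5Z)-7-hydroxy-3-methylhepta-2,5-dien-1-yl acetate
Product: 7 (2E,5R,6R)-5,6-dichloro-7-hydroxy-3-methylhept-2-en-1-yl acetate
Conditions: ClTi(Oi-Pr)3, t-BuOCl, chiral tridentate Schiff-base amino-alcohol ligand (30 mol%), hexanes, −20 °C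
Reagents that add atoms: tert-butyl hypochlorite, CC(C)(C)OCl; chlorotitanium triisopropoxide, CC(C)O[Ti](Cl)(OC(C)C)OC(C)C
Why: Titanium-mediated, alcohol-directed enantioselective dichlorination should add Cl2 anti across only the alkene next to the titanium-bound carbinol, so the Z-alkene gives the dichloride that becomes trans-diequatorial C2/C3 (absolute sense set by the ligand).

Step 6
Reactants: 7 (2E,5R,6R)-5,6-dichloro-7-hydroxy-3-methylhept-2-en-1-yl acetate
Product: 9 methyl (2R,3R,5E)-7-acetoxy-2,3-dichloro-5-methylhept-5-enoate, via carboxylic acid 8 (not isolated)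
Conditions: TEMPO (cat.), PhI(OAc)2, MeCN/pH 7 buffer, 0 °C → rt; then Me3SiCHN2, PhMe/MeOH, 0 °C
Reagents that add atoms: water, O; trimethylsilyldiazomethane, C[Si](C)(C)C=[N+]=[N-]
Why: Oxoammonium oxidation of the primary alcohol through the aldehyde hydrate to the acid, then diazoalkane esterification, avoids any base that could close the chlorohydrin or epimerize the α-chloro centre.

Step 7
Reactants: 9 methyl (2R,3R,5E)-7-acetoxy-2,3-dichloro-5-methylhept-5-enoate
Product: 10 (2E,5R,6R)-5,6-dichloro-3,7-dimethyloct-2-ene-1,7-diol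
Conditions: MeMgBr (excess), CeCl3, THF, −78 → −20 °C; NH4Cl quench at low temperature
Reagents that add atoms: methylmagnesium bromide, C[Mg]Br
Why: Double Grignard addition (cerium-assisted, low basicity) should build the gem-dimethyl carbinol at C4 and cleave the acetate in the same operation; the cold quench keeps the magnesium chlorohydrin alkoxide from closing to an epoxide.

Step 8
Reactants: 10 (2E,5R,6R)-5,6-dichloro-3,7-dimethyloct-2-ene-1,7-diol
Product: 11 (3R,4R,6E)-8-bromo-3,4-dichloro-2,6-dimethyloct-6-en-2-ol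
Conditions: CBr4, PPh3, CH2Cl2, −20 °C
Reagents that add atoms: carbon tetrabromide, BrC(Br)(Br)Br
Why: The Appel reaction should be selective for the primary allylic alcohol over the hindered tertiary carbinol.

Step 9
Reactants: 11 (3R,4R,6E)-8-bromo-3,4-dichloro-2,6-dimethyloct-6-en-2-ol; 12 methyl acetoacetate
Product: 13 methyl (6E,9R,10R)-9,10-dichloro-11-hydroxy-7,11-dimethyl-3-oxododec-6-enoate
Conditions: NaH, then n-BuLi, THF, 0 °C (dianion of 12, excess); add 11 at −78 → −40 °C; AcOH quench at −40 °C
Reagents that add atoms: none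
Why: γ-Alkylation of the acetoacetate dianion with the allylic bromide installs the β-keto ester terminator; one equivalent of dianion is sacrificed to the tertiary OH, and the low temperature should keep its lithium alkoxide from displacing the neighbouring chloride.

Step 10
Reactants: 13 methyl (6E,9R,10R)-9,10-dichloro-11-hydroxy-7,11-dimethyl-3-oxododec-6-enoate
Product: 14 methyl (1R,4aR,6R,7R,8aS)-6,7-dichloro-5,5,8a-trimethyl-2-oxodecahydronaphthalene-1-carboxylate (2α,3β-dichloro-8-oxo, 9β-CO2Me, 5α-H, 10β-CH3)
Conditions: EtAlCl2 (3 equiv), CH2Cl2, −78 → −20 °C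
Reagents that add atoms: none
Why: Cation–olefin bicyclization: the aluminium alkoxide of the tertiary carbinol ionizes with help from the C3 chlorine (chloriranium), the E-alkene and the aluminium enolate of the β-keto ester close rings A and B through a chair–chair transition state with both C–Cl bonds equatorial, which sets C5 and C10 (trans-decalin), and the enolizable C9 ester settles equatorial.

Step 11
Reactants: 14 bicyclic β-keto ester
Product: 16 methyl 2α,3β-dichloro-8-oxo-6-ene decalin-9β-carboxylate (6,7-didehydro derivative of 14), via 7α-phenylselanyl ketone 15 (not isolated)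
Conditions: LiN(i-Pr)2 (2.2 equiv), THF, −78 °C; PhSeBr; then H2O2, pyridine, CH2Cl2, 0 °C → rt
Reagents that add atoms: none
Why: The β-keto ester dianion should be selenenylated at its more reactive C7 terminus, and selenoxide syn-elimination can only go towards C6 (C9 has no usable β-hydrogen), giving the C6=C7 enone.

Step 12
Reactants: 16 enone
Product: 18 methyl 2α,3β-dichloro-6α-hydroxy-8-oxo decalin-9β-carboxylate, via 6α-pinacolboronate 17 (not isolated)
Conditions: B2pin2, CuCl (cat.), Xantphos (cat.), NaOt-Bu (cat.), MeOH, THF, rt; then H2O2, pH 7 phosphate buffer, 0 °C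
Reagents that add atoms: hydrogen peroxide, OO
Why: Copper-catalysed conjugate borylation should deliver boron to C6 from the α face (the β face is blocked by the axial methyls on C4 and C10), and buffered oxidation with retention gives the 6α-alcohol without retro-aldol or dehydration.

Step 13
Reactants: 18 6α-hydroxy β-keto ester
Product: 19 methyl 2α,3β-dichloro-6α-hydroxy-8-methylene decalin-9β-carboxylate
Conditions: Zn, CH2Br2, TiCl4, THF/CH2Cl2, 0 °C → rt
Reagents that add atoms: dibromomethane, BrCBr
Why: Lombardo methylenation is non-basic, so it should convert the enolizable C8 ketone into the exocyclic C8=C17 alkene in the presence of the ester and the free β-hydroxyl.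

Step 14
Reactants: 19 methylene ester
Product: 20 2α,3β-dichloro-9β-(hydroxymethyl)-8-methylene decalin-6α-ol (4,4,10-trimethyl)
Conditions: i-Bu2AlH (excess), CH2Cl2, −78 → 0 °C; Rochelle salt work-up
Reagents that add atoms: none
Why: Hydride reduction of the ester to the primary C11 alcohol leaves alkene and chlorides untouched.

Step 15
Reactants: 20 diol
Product: 21 9β-(bromomethyl)-2α,3β-dichloro-8-methylene decalin-6α-ol (4,4,10-trimethyl)
Conditions: CBr4, PPh3, CH2Cl2, 0 °C
Reagents that add atoms: carbon tetrabromide, BrC(Br)(Br)Br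
Why: The Appel reaction should brominate only the primary C11 alcohol; the 6α-hydroxyl is shielded by the 4α-methyl and the ring junction.

**Lactone acid fragment (steps 16–18)**

Step 16
Reactants: 22 dimethyl (S)-malate; 23 tert-butyl bromoacetate
Product: 24 3-tert-butyl 1,2-dimethyl (1S,2R)-1-hydroxypropane-1,2,3-tricarboxylate
Conditions: LiN(SiMe3)2 (2.2 equiv), THF, −78 → −20 °C; then 23
Reagents that add atoms: none
Why: Frater–Seebach alkylation of the malate alkoxide-enolate occurs anti to the alkoxide in the chelated dianion and sets the future C13 as R.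

Step 17
Reactants: 24 triester
Product: 25 (2S,3R)-5-tert-butoxy-2-hydroxy-3-(methoxycarbonyl)-5-oxopentanoic acid
Conditions: LiOH (1.05 equiv), THF/H2O, 0 °C; aq. HCl to pH 3
Reagents that add atoms: lithium hydroxide, [Li+].[OH-]
Why: Chemoselective saponification: the α-hydroxy methyl ester is activated by the neighbouring hydroxyl and unhindered, while the α-branched methyl ester and the tert-butyl ester should survive.

Step 18
Reactants: 25 hydroxy acid
Product: 26 (2S,3R)-3-(methoxycarbonyl)-5-oxotetrahydrofuran-2-carboxylic acid (cis)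
Conditions: CF3CO2H, CH2Cl2, rt; then toluene, 60 °C
Reagents that add atoms: none
Why: Acidolysis of the tert-butyl ester followed by acid-catalysed γ-lactonization of the freed acid onto the C2 hydroxyl gives the lactone and leaves only the C12 carboxyl free.

**Fragment union and end game (steps 19–23)**

Step 19
Reactants: 21 decalin bromide; 26 lactone acid
Product: 27 methyl (2S,3R)-2-{[2α,3β-dichloro-6α-hydroxy-8-methylene decalin-9β-yl]methyl}-5-oxotetrahydrofuran-3-carboxylate (trans lactone)
Conditions: Ir[dF(CF3)ppy]2(dtbbpy)PF6 (2 mol%), NiCl2·glyme (10 mol%), 4,4′-dimethoxy-2,2′-bipyridine (10 mol%), K2CO3, H2O, MeCN, blue LEDs, rt; 26 in excess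
Reagents that add atoms: none
Why: The photoexcited trivalent iridium complex oxidizes the carboxylate of 26, CO2 is lost and the lactone α-oxy radical at C12 forms; low-valent nickel (zerovalent or monovalent) adds the primary C11–Br bond of 21, captures the radical and the resulting trivalent dialkylnickel reductively eliminates to form C11–C12. The closest known reaction type is the metallaphotoredox decarboxylative sp3–sp3 cross-coupling of α-oxy acids with primary alkyl bromides. No ring is closed. The new stereocentre C12 is controlled by the C13 ester on the five-membered lactone: the nickel-bound ring carbon prefers the face trans to it, so the original C12 configuration is irrelevant and the 12S,13R relationship should result. The step needs cross- over homo-coupling and must leave the two secondary chlorides, the exocyclic alkene and the lactone alone; this is secured because the only bond nickel can add to is the primary C–Br, the only oxidizable carboxylate is on 26, and the free 6α-hydroxyl is inert.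

Step 20
Reactants: 27 coupled lactone ester
Product: 29 2α,3β-dichloro-6α,12-dihydroxylabd-8(17)-ene-15,16-dicarboximide (12S,13R), via hydroxy amide ester 28 (not isolated)
Conditions: NH3 (7 M in MeOH), 0 °C → rt; then K2CO3 (cat.), MeOH, rt
Reagents that add atoms: ammonia, N
Why: Ammonolysis opens the lactone (freeing the C12 hydroxyl) and the resulting primary amide acylates itself on the neighbouring methyl ester (5-exo imide formation); no stereocentre is touched, and the base-labile β,γ-enone is not yet present.

Step 21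
Reactants: 29 diol imide
Product: 30 12-O-triethylsilyl ether of 29
Conditions: Et3SiCl, imidazole, DMF, 0 °C
Reagents that add atoms: chlorotriethylsilane, CC[Si](Cl)(CC)CC
Why: Silylation should take the less hindered acyclic C12 carbinol and spare the 6α-hydroxyl, which is flanked by the gem-dimethyl carbon and the ring junction.

Step 22
Reactants: 30 silyl ether
Product: 31 12-O-triethylsilyl haterumaimide B (6-ketone)
Conditions: Dess–Martin periodinane, NaHCO3, CH2Cl2, 0 °C → rt
Reagents that add atoms: none
Why: Buffered Dess–Martin oxidation turns the remaining 6α-alcohol into the C6 ketone under neutral conditions, so the exocyclic β,γ-enone is not pulled into conjugation.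

Step 23
Reactants: 31 silyl-protected ketone
Product: 32 haterumaimide B
Conditions: HF·pyridine, pyridine, THF, 0 °C
Reagents that add atoms: none
Why: Buffered fluoride desilylation frees the C12 hydroxyl without base, which would isomerize the 8(17)-ene into conjugation with the C6 ketone.

**Compound list**

1 | 3-methylbut-2-en-1-yl acetate (prenyl acetate) | CC(C)=CCOC(C)=O | starting material
2 | (2E)-4-hydroxy-3-methylbut-2-en-1-yl acetate | CC(=O)OC/C=C(C)/CO | intermediate
3 | (2E)-4-bromo-3-methylbut-2-en-1-yl acetate | CC(=O)OC/C=C(C)/CBr | intermediate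
4 | prop-2-yn-1-ol | OCC#C | starting material
5 | (2E)-7-hydroxy-3-methylhept-2-en-5-yn-1-yl acetate | CC(=O)OC/C=C(C)/CC#CCO | intermediate
6 | (2E,5Z)-7-hydroxy-3-methylhepta-2,5-dien-1-yl acetate | CC(=O)OC/C=C(C)/C/C=C\CO | intermediate
7 | (2E,5R,6R)-5,6-dichloro-7-hydroxy-3-methylhept-2-en-1-yl acetate | OC[C@@H](Cl)[C@H](Cl)C/C(C)=C/COC(C)=O | intermediate
8 | (2R,3R,5E)-7-acetoxy-2,3-dichloro-5-methylhept-5-enoic acid | OC(=O)[C@@H](Cl)[C@H](Cl)C/C(C)=C/COC(C)=O | intermediate (not isolated)
9 | methyl (2R,3R,5E)-7-acetoxy-2,3-dichloro-5-methylhept-5-enoate | COC(=O)[C@@H](Cl)[C@H](Cl)C/C(C)=C/COC(C)=O | intermediate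
10 | (2E,5R,6R)-5,6-dichloro-3,7-dimethyloct-2-ene-1,7-diol | OC(C)(C)[C@@H](Cl)[C@H](Cl)C/C(C)=C/CO | intermediate
11 | (3R,4R,6E)-8-bromo-3,4-dichloro-2,6-dimethyloct-6-en-2-ol | OC(C)(C)[C@@H](Cl)[C@H](Cl)C/C(C)=C/CBr | intermediate
12 | methyl acetoacetate | CC(=O)CC(=O)OC | starting material
13 | methyl (6E,9R,10R)-9,10-dichloro-11-hydroxy-7,11-dimethyl-3-oxododec-6-enoate | OC(C)(C)[C@@H](Cl)[C@H](Cl)C/C(C)=C/CCC(=O)CC(=O)OC | intermediate
14 | methyl (1R,4aR,6R,7R,8aS)-6,7-dichloro-5,5,8a-trimethyl-2-oxodecahydronaphthalene-1-carboxylate | O=C1CC[C@H]2C(C)(C)[C@@H](Cl)[C@H](Cl)C[C@]2(C)[C@H]1C(=O)OC | intermediate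
15 | 7α-phenylselanyl derivative of 14 | O=C1[C@H]([Se]c3ccccc3)C[C@H]2C(C)(C)[C@@H](Cl)[C@H](Cl)C[C@]2(C)[C@H]1C(=O)OC | intermediate (not isolated)
16 | 6,7-didehydro derivative of 14 (C6=C7 enone) | O=C1C=C[C@H]2C(C)(C)[C@@H](Cl)[C@H](Cl)C[C@]2(C)[C@H]1C(=O)OC | intermediate
17 | 6α-(pinacolatoboryl) derivative of 14 | O=C1C[C@H](B3OC(C)(C)C(C)(C)O3)[C@H]2C(C)(C)[C@@H](Cl)[C@H](Cl)C[C@]2(C)[C@H]1C(=O)OC | intermediate (not isolated)
18 | 6α-hydroxy derivative of 14 | O=C1C[C@H](O)[C@H]2C(C)(C)[C@@H](Cl)[C@H](Cl)C[C@]2(C)[C@H]1C(=O)OC | intermediate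
19 | methyl 2α,3β-dichloro-6α-hydroxy-4,4,10-trimethyl-8-methylene-trans-decalin-9β-carboxylate | C=C1C[C@H](O)[C@H]2C(C)(C)[C@@H](Cl)[C@H](Cl)C[C@]2(C)[C@H]1C(=O)OC | intermediate
20 | 2α,3β-dichloro-9β-(hydroxymethyl)-4,4,10-trimethyl-8-methylene-trans-decalin-6α-ol | C=C1C[C@H](O)[C@H]2C(C)(C)[C@@H](Cl)[C@H](Cl)C[C@]2(C)[C@H]1CO | intermediate
21 | 9β-(bromomethyl)-2α,3β-dichloro-4,4,10-trimethyl-8-methylene-trans-decalin-6α-ol | C=C1C[C@H](O)[C@H]2C(C)(C)[C@@H](Cl)[C@H](Cl)C[C@]2(C)[C@H]1CBr | intermediate
22 | dimethyl (S)-malate | COC(=O)C[C@H](O)C(=O)OC | starting material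
23 | tert-butyl bromoacetate | CC(C)(C)OC(=O)CBr | starting material
24 | 3-tert-butyl 1,2-dimethyl (1S,2R)-1-hydroxypropane-1,2,3-tricarboxylate | COC(=O)[C@@H](O)[C@@H](CC(=O)OC(C)(C)C)C(=O)OC | intermediate
25 | (2S,3R)-5-tert-butoxy-2-hydroxy-3-(methoxycarbonyl)-5-oxopentanoic acid | OC(=O)[C@@H](O)[C@@H](CC(=O)OC(C)(C)C)C(=O)OC | intermediate
26 | (2S,3R)-3-(methoxycarbonyl)-5-oxotetrahydrofuran-2-carboxylic acid | OC(=O)[C@H]1OC(=O)C[C@H]1C(=O)OC | intermediate
27 | methyl (2S,3R)-2-{[2α,3β-dichloro-6α-hydroxy-4,4,10-trimethyl-8-methylene-trans-decalin-9β-yl]methyl}-5-oxotetrahydrofuran-3-carboxylate | C=C1C[C@H](O)[C@H]2C(C)(C)[C@@H](Cl)[C@H](Cl)C[C@]2(C)[C@H]1C[C@@H]3OC(=O)C[C@H]3C(=O)OC | intermediate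
28 | hydroxy amide ester from lactone opening of 27 (C15 carboxamide, C16 methyl ester, 6α,12-diol) | C=C1C[C@H](O)[C@H]2C(C)(C)[C@@H](Cl)[C@H](Cl)C[C@]2(C)[C@H]1C[C@H](O)[C@@H](CC(N)=O)C(=O)OC | intermediate (not isolated)
29 | 2α,3β-dichloro-6α,12-dihydroxylabd-8(17)-ene-15,16-dicarboximide (12S,13R) | C=C1C[C@H](O)[C@H]2C(C)(C)[C@@H](Cl)[C@H](Cl)C[C@]2(C)[C@H]1C[C@H](O)[C@H]1CC(=O)NC1=O | intermediate
30 | 12-O-triethylsilyl ether of 29 | C=C1C[C@H](O)[C@H]2C(C)(C)[C@@H](Cl)[C@H](Cl)C[C@]2(C)[C@H]1C[C@H](O[Si](CC)(CC)CC)[C@H]1CC(=O)NC1=O | intermediate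
31 | 12-O-triethylsilyl haterumaimide B | C=C1CC(=O)[C@H]2C(C)(C)[C@@H](Cl)[C@H](Cl)C[C@]2(C)[C@H]1C[C@H](O[Si](CC)(CC)CC)[C@H]1CC(=O)NC1=O | intermediate
32 | haterumaimide B: 2α,3β-dichloro-12-hydroxy-6-oxolabd-8(17)-ene-15,16-dicarboximide (12S,13R; 5α-H, 9α-H, 10β-CH3) | C=C1CC(=O)[C@H]2C(C)(C)[C@@H](Cl)[C@H](Cl)C[C@]2(C)[C@H]1C[C@H](O)[C@H]1CC(=O)NC1=O | target

**Counts and risks**

Total step count: 23. Longest linear sequence: 20 steps (steps 1–15 and 19–23).

Steps most likely to fail:

1. Step 19 (fragment coupling). The hindered, β-branched primary bromide may engage nickel slowly, so that the lactone radical dimerizes or is reduced. The transient homoallyl radical at C11 may rearrange through 3-exo closure and ring opening. Facial control at C12 may erode, or the lactone may hydrolyse in the aqueous carbonate medium. Fallback: a decarboxylative Negishi-type coupling in which C11 is a preformed organozinc and never a free radical. Bromide 21 is silylated (Et3SiCl, imidazole) to triethylsilyl ether F1, and zinc insertion (Zn dust, LiCl, THF, 50 °C) gives alkylzinc bromide F2. Acid 26 is converted with N-hydroxyphthalimide and N,N′-diisopropylcarbodiimide into redox-active ester F3. NiCl2·glyme with 4,4′-di-tert-butyl-2,2′-bipyridine in THF/DMF then couples F2 with F3 to silylated lactone F4, and HF·pyridine removes the silyl group to rejoin the route at 27.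

2. Step 10 (bicyclization). Ionization of the β-chloro tertiary carbinol may be outrun by elimination to the isopropenyl compound, by O- instead of C-cyclization of the β-keto ester, or by a competing chair with axial chlorines. Fallback: generate the same cation by protonation instead of ionization. Alcohol 13 is dehydrated with the Burgess reagent (benzene, 50 °C) to isopropenyl β-keto ester F5, which is cyclized with ClSO3H in 2-nitropropane at −78 °C (protonation of the 1,1-disubstituted alkene gives the chlorine-bridged C4 cation) to rejoin the route at 14.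

3. Step 13 (methylenation). The β-keto ester may enolize instead of reacting, or the Lewis-acidic reagent may dehydrate the β-hydroxy ketone back to the enone. Fallback: a two-stage Peterson olefination. Alcohol 18 is silylated (Et3SiOTf, 2,6-lutidine) to triethylsilyl ether F6, Me3SiCH2Li/CeCl3 (THF, −78 °C) adds to the C8 ketone from the α face to give β-hydroxysilane F7, and HF·pyridine effects the elimination and removes the triethylsilyl group in the same operation, rejoining the route at 19.

Further compounds
F1 | step 19 | 6-O-triethylsilyl ether of bromide 21 | C=C1C[C@H](O[Si](CC)(CC)CC)[C@H]2C(C)(C)[C@@H](Cl)[C@H](Cl)C[C@]2(C)[C@H]1CBr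
F2 | step 19 | alkylzinc bromide from F1 | C=C1C[C@H](O[Si](CC)(CC)CC)[C@H]2C(C)(C)[C@@H](Cl)[C@H](Cl)C[C@]2(C)[C@H]1C[Zn]Br
F3 | step 19 | N-(acyloxy)phthalimide ester of acid 26 | O=C(ON1C(=O)c2ccccc2C1=O)[C@H]3OC(=O)C[C@H]3C(=O)OC
F4 | step 19 | 6-O-triethylsilyl ether of lactone 27 | C=C1C[C@H](O[Si](CC)(CC)CC)[C@H]2C(C)(C)[C@@H](Cl)[C@H](Cl)C[C@]2(C)[C@H]1C[C@@H]3OC(=O)C[C@H]3C(=O)OC
F5 | step 10 | methyl (6E,9R,10R)-9,10-dichloro-7,11-dimethyl-3-oxododeca-6,11-dienoate | C=C(C)[C@@H](Cl)[C@H](Cl)C/C(C)=C/CCC(=O)CC(=O)OC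
F6 | step 13 | 6-O-triethylsilyl ether of ketone 18 | O=C1C[C@H](O[Si](CC)(CC)CC)[C@H]2C(C)(C)[C@@H](Cl)[C@H](Cl)C[C@]2(C)[C@H]1C(=O)OC
F7 | step 13 | 8β-hydroxy-8α-(trimethylsilylmethyl) adduct of F6 | C[Si](C)(C)C[C@]1(O)C[C@H](O[Si](CC)(CC)CC)[C@H]2C(C)(C)[C@@H](Cl)[C@H](Cl)C[C@]2(C)[C@H]1C(=O)OC
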